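## Analysis of the target

Target 15 is a diaryl ether of two 1,3,5-trioxygenated benzene rings. It has no stereocentre and no ring that must be constructed, so every skeletal carbon can be bought as part of a benzene derivative. Ring A is numbered A1 (sulfated oxygen), A3 (free hydroxyl) and A5 (ether carbon). Ring B is numbered B1 (ether carbon), B2 and B6 (free hydroxyls) and B4 (sulfated oxygen), so ring B is symmetric about the B1–B4 axis. Six oxygens of almost equal reactivity must end in three states (one bridging, three free, two sulfated), so the task is one of differentiation. The aryl hydrogen sulfates are cleaved by acid, including their own acidity, and make every compound that carries them a polar salt, so they have to come last. The polyphenol rings are electron-rich and prone to oxidation and C-alkylation. The hardest bond is B1–O: B1 lies between two oxygen-bearing carbons, so it is hindered and deactivated as an electrophile, and ring A offers no activation either. The strategy rests on B2 and B6, the two carbons flanking B1. As formyl carbons they make B1 a strong electrophile for ether formation, and they can then be exchanged for the two hydroxyls by migration of B2 and B6 from carbon to oxygen. B4 and A1, each meta to the other substituents of its ring, are marked by bromine atoms that later become the sulfated oxygens.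

## Retrosynthetic reasoning

Target 15 to 14: the three benzylic C–O bonds at A3, B2 and B6 are cut last. Benzyl ethers are chosen for the hydroxyls that stay free because hydrogenolysis is neutral and leaves aryl sulfate monoesters intact, whereas acid-labile groups would endanger the S–O bonds. The forward step has to remove three benzyl groups from a dianionic substrate without hydrolysing a sulfate.

14 to 13: the two S–O bonds are cut. Diol 13 has exactly two free hydroxyls, at A1 and B4, so the sulfation needs no selectivity and only has to go to completion on both.

13 to 12 to 11: the C–O bonds at A1 and B4 are traced back to C–B bonds in bis(boronate) 12 and to C–Br bonds in dibromide 11. Bromine is inert to the base, peracid and alkylation conditions of the earlier steps, and both positions are unhindered for palladium insertion. A bromine at A1, rather than a third and separately protected oxygen, gains three things: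
- ring A is not a strongly nucleophilic 1,3,5-trioxygenated ring when excess peracid is present;
- the ring A building block 7 needs a single mono-alkylation of a symmetric diol instead of two statistical protections;
- no acid-labile acetal has to be cleaved next to electron-rich rings, where the released electrophile could alkylate carbon.
Both sulfation sites are then unveiled in one operation.

11 to 10: the two O–benzyl bonds at B2 and B6 are cut, leading to resorcinol 10, whose only free hydroxyls are these two.

10 to 8 (through 9): this is the central disconnection. The B2–O and B6–O bonds are cut and each oxygen is replaced by a formyl carbon, giving dialdehyde 8. In the forward direction a peracid must make B2 and B6 migrate from carbon to oxygen, and the two formate esters of 9 are then removed. Cutting here means the oxygens flanking B1 are absent when the ether bond is made; in their place stand two acceptor groups that activate B1.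

8 to 5 and 7: the B1–O bond is cut on the ring B side. In fluoro dialdehyde 5 the fluorine is ortho to two formyl groups, so phenol 7, an unhindered nucleophile, can displace it by addition–elimination. The opposite polarity would require a hindered 2,6-disubstituted phenol to attack an unactivated ring A.

5 to 2 to 1, and 7 to 6: the C–C bond to the second formyl group is cut. Acetal 2 has only one hydrogen ortho to fluorine, the most acidic ring position, so deprotonation and formylation place the new carbon where it is needed. Acetal 2 comes from aldehyde 1 by masking the carbonyl. Phenol 7 is disconnected at its O–benzyl bond to the symmetric diol 6.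

## Alternatives that were turned down

Alternative 1: The two sulfated oxygens are disconnected to C–H bonds. Tripivalate A1, 2-[3-(pivaloyloxy)phenoxy]-1,3-phenylene bis(2,2-dimethylpropanoate), would be borylated with [Ir(OMe)(cod)]2, 4,4'-di-tert-butyl-2,2'-bipyridine and B2pin2 at its only two ring positions without an ortho substituent, A1 and B4. KHSO5 in the same pot would then give diol A2, 5-hydroxy-2-[3-hydroxy-5-(pivaloyloxy)phenoxy]-1,3-phenylene bis(2,2-dimethylpropanoate).
- For: the steric preference of iridium borylation points at exactly the two carbons that need oxygen. No halogen is carried, one pot replaces steps 7 and 8 of the chosen route, and pivalates can be removed by base in the presence of sulfate salts without a hydrogenation catalyst. On end-game economy this alternative is stronger.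
- Against: it leaves the hardest bond unsolved. A1 already contains the ether flanked by two oxygens, and making it needs a copper-mediated coupling at a hindered, electron-rich carbon or else a device like the one chosen here. Ring A of A1 also has two C–H bonds (A4, A6) with only one ortho neighbour, so site selection depends on relative rates and not on an atom already in place. Three hindered pivalates must finally be cleaved from a dianion by a strong nucleophilic base.
- Comparison: the chosen route gives up the one-pot C–H oxidation. In return it offers an activated, predictable construction of B1–O and fixes both sulfation sites by bromines bought with 1 and 6.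

Alternative 2: Ring B is disconnected across B2–B3, B4–B5 and B1–B2. Heating racemic cyclobutenone A3, 4-[3-(benzyloxy)-5-(methoxymethoxy)phenoxy]-3-(benzyloxy)cyclobut-2-en-1-one, with (triisopropylsilyloxy)ethyne A4 would open A3 to a vinylketene. A [2+2] addition of the alkyne, a second ring opening, a 6π electrocyclisation and tautomerisation would then give phenol A5, 2-[3-(benzyloxy)-5-(methoxymethoxy)phenoxy]-3-(benzyloxy)-5-(triisopropylsilyloxy)phenol.
- For: ring B arrives with all four oxygens, and B4 is already distinguished as a silyl ether. B1–O is never made on an aromatic carbon, and no peracid or palladium is needed. On the direct delivery of the B4 oxygen it is stronger than the chosen route.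
- Against: A3 has to come from an aryloxyketene and a benzyl ynol ether, and A4 is a moisture-sensitive ynol ether, so three reactive partners must be prepared and handled. The ring A piece is an unsymmetrically diprotected 1,3,5-triol, accessible only by statistical protection. The B2/B6 differentiation it creates is of no use for a target that is symmetric there. The step count to A3 is higher than the four steps to 8.
- Comparison: the chosen route uses bench-stable intermediates and treats B2 and B6 alike, as the target does.

Alternative 3: Ring B is disconnected at B2–B3 and B5–B6. Dimethyl 2-[3-(benzyloxy)-5-(methoxymethoxy)phenoxy]malonate A6 would acylate both α-carbons of dimethyl 3-oxopentanedioate A7 under NaOMe in hot methanol. The product would be dimethyl 5-[3-(benzyloxy)-5-(methoxymethoxy)phenoxy]-2,4,6-trihydroxyisophthalate A8.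
- For: B1–O is formed by simple substitution at the sp3 malonate carbon, the building blocks are cheap, and no transition metal is used. On the ease of making the ether bond it is at least as strong as the chosen route.
- Against: A8 carries two ester groups at B3 and B5 that are absent from the target. Their removal needs hydrolysis and double decarboxylation of an oxidation-prone aryloxy triol, with an acid-labile acetal present. The three ring B hydroxyls emerge free and similar, so B4 would have to be sulfated selectively with nothing in their origin to distinguish them. A6 is deprotonated under the reaction conditions, which blunts its electrophilicity. The statistically protected ring A piece is needed again.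
- Comparison: the chosen route distinguishes the three ring B oxygens by where they come from (two from formyl groups, one from bromine) and has no carbon to excise afterwards.

Key step: step 5

Remark on the chemistry: the aryl hydrogen sulfates 14 and 15 are drawn as free acids to match the target. Both would be handled as disodium salts, and the acid form of 15 would be released only at the end on a sulfonic acid resin in the cold, because free aryl hydrogen sulfates hydrolyse on standing.

## Route

Step 1
Reactants: 1 5-bromo-2-fluorobenzaldehyde
Product: 2 4-bromo-2-(dimethoxymethyl)-1-fluorobenzene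
Conditions: HC(OMe)3, TsOH·H2O (cat.), MeOH, reflux; Et3N quench
Reagents that add atoms: trimethyl orthoformate, COC(OC)OC; methanol, CO
Why: Acid-catalysed acetalisation, driven by the orthoformate, which takes up the water released. The acetal shields the carbonyl from the amide base of step 2 and occupies one of the two positions ortho to fluorine.

Step 2
Reactants: 2 4-bromo-2-(dimethoxymethyl)-1-fluorobenzene
Product: 5 5-bromo-2-fluorobenzene-1,3-dicarbaldehyde, via aryllithium 3 (not isolated), via acetal aldehyde 4 (not isolated)
Conditions: LiN(iPr)2, THF, −78 °C; DMF, −78 °C; then 2 M HCl, THF, rt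
Reagents that add atoms: N,N-dimethylformamide, CN(C)C=O; water, O
Why: Directed ortho-lithiation and formylation: fluorine acidifies its single remaining ortho hydrogen most strongly, and the hindered amide base deprotonates without exchanging bromine, as is known for para-bromofluoroarenes. The aryllithium adds to DMF, and the acid work-up collapses the hemiaminal and hydrolyses the dimethyl acetal.

Step 3
Reactants: 6 5-bromobenzene-1,3-diol
Product: 7 3-(benzyloxy)-5-bromophenol
Conditions: BnBr (1 equiv), 6 (3 equiv), K2CO3, acetone, reflux; excess 6 recovered from the aqueous washings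
Reagents that add atoms: benzyl bromide, BrCc1ccccc1
Why: Williamson ether synthesis on a symmetric diol. The threefold excess of the inexpensive diol should keep double benzylation low, and the water-soluble diol is separated by extraction.

Step 4
Reactants: 5 5-bromo-2-fluorobenzene-1,3-dicarbaldehyde; 7 3-(benzyloxy)-5-bromophenol
Product: 8 2-[3-(benzyloxy)-5-bromophenoxy]-5-bromobenzene-1,3-dicarbaldehyde
Conditions: K2CO3, DMF, rt
Reagents that add atoms: none
Why: Nucleophilic aromatic substitution by addition–elimination: the two ortho formyl groups stabilise the Meisenheimer complex, and fluoride is the best leaving group for this mechanism. Neither bromine is activated, so only B1 should react.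

Step 5
Reactants: 8 2-[3-(benzyloxy)-5-bromophenoxy]-5-bromobenzene-1,3-dicarbaldehyde
Product: 10 2-[3-(benzyloxy)-5-bromophenoxy]-5-bromobenzene-1,3-diol, via bis(formate) 9 (not isolated)
Conditions: mCPBA (4 equiv), CH2Cl2, 0 → 40 °C; aq Na2S2O3/NaHCO3 wash; then K2CO3 (cat.), MeOH, 0 °C → rt
Reagents that add atoms: 3-chloroperoxybenzoic acid, O=C(OO)c1cccc(Cl)c1
Why: Each formyl carbon is attacked by the peracid to give a tetrahedral peroxy hemiacetal (Criegee adduct), in which ring carbon B2, and in the second event B6, shifts from the former carbonyl carbon to the adjacent peroxide oxygen as 3-chlorobenzoate departs. This is the Baeyer–Villiger oxidation of an aromatic aldehyde (the peracid form of the Dakin oxidation), known for ortho-alkoxy- and ortho-aryloxybenzaldehydes and for aromatic dialdehydes. Bis(formate) 9 is not purified: once the peracid has been washed out, catalytic methoxide transfers both formyl groups to methanol and frees resorcinol 10. No ring is closed and no stereocentre is created, so the selectivity at stake is which group migrates. Aryl migration is needed over hydride migration, which would end in a benzoic acid; it is favoured by the lone pair of the B1 ether oxygen ortho to both migrating carbons, which stabilises the electron-deficient transition state, and by the relief of crowding when a tetrahedral carbon in a 1,2,3-trisubstituted array is replaced by oxygen. The formyl and bromo groups meta to each migrating carbon work against it, which is why excess peracid and gentle heating are planned. Ring A carries bromine instead of a third oxygen and should be too weak a nucleophile to be hydroxylated by the peracid, and the formate esters keep ring B deactivated until the oxidant is gone.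

Step 6
Reactants: 10 2-[3-(benzyloxy)-5-bromophenoxy]-5-bromobenzene-1,3-diol
Product: 11 1,3-bis(benzyloxy)-2-[3-(benzyloxy)-5-bromophenoxy]-5-bromobenzene
Conditions: BnBr (2.4 equiv), K2CO3, DMF, rt → 50 °C
Reagents that add atoms: benzyl bromide, BrCc1ccccc1
Why: Twofold Williamson etherification of the only free hydroxyls. It also protects the oxidation-prone resorcinol before the metal-catalysed and oxidative steps.

Step 7
Reactants: 11 1,3-bis(benzyloxy)-2-[3-(benzyloxy)-5-bromophenoxy]-5-bromobenzene
Product: 12 2-{3-(benzyloxy)-5-[2,6-bis(benzyloxy)-4-(4,4,5,5-tetramethyl-1,3,2-dioxaborolan-2-yl)phenoxy]phenyl}-4,4,5,5-tetramethyl-1,3,2-dioxaborolane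
Conditions: B2pin2 (2.6 equiv), PdCl2(dppf) (cat.), KOAc, 1,4-dioxane, 90 °C
Reagents that add atoms: bis(pinacolato)diboron, CC1(C)OB(OC1(C)C)B1OC(C)(C)C(C)(C)O1
Why: Twofold Miyaura borylation: zerovalent palladium inserts into each C–Br bond, acetate assists transmetalation with the diboron reagent, and reductive elimination forms the C–B bond. Both bromines are flanked by hydrogens, and the weak base KOAc disfavours Suzuki coupling of product with substrate.

Step 8
Reactants: 12 2-{3-(benzyloxy)-5-[2,6-bis(benzyloxy)-4-(4,4,5,5-tetramethyl-1,3,2-dioxaborolan-2-yl)phenoxy]phenyl}-4,4,5,5-tetramethyl-1,3,2-dioxaborolane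
Product: 13 3,5-bis(benzyloxy)-4-[3-(benzyloxy)-5-hydroxyphenoxy]phenol
Conditions: 30% H2O2, aq NaOH, THF, 0 °C; then aq Na2S2O3, NH4Cl
Reagents that add atoms: hydrogen peroxide, OO
Why: Oxidation of arylboronates: hydroperoxide adds to boron, the aryl group shifts from boron to oxygen, and the borate ester is hydrolysed. Low temperature and a prompt reductive quench limit further oxidation of the electron-rich phenols.

Step 9
Reactants: 13 3,5-bis(benzyloxy)-4-[3-(benzyloxy)-5-hydroxyphenoxy]phenol
Product: 14 3,5-bis(benzyloxy)-4-[3-(benzyloxy)-5-(sulfooxy)phenoxy]phenyl hydrogen sulfate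
Conditions: SO3·pyridine (6 equiv), pyridine, 45 °C; then Dowex 50W (Na+ form), MeOH–H2O
Reagents that add atoms: sulfur trioxide–pyridine complex, O=S(=O)([O-])[n+]1ccccc1
Why: O-Sulfation of phenols by transfer of SO3 from its pyridine complex. The hydroxyls at A1 and B4 are the only free ones, and both are unhindered. The cation exchange removes pyridinium, which would poison the catalyst of step 10.

Step 10
Reactants: 14 3,5-bis(benzyloxy)-4-[3-(benzyloxy)-5-(sulfooxy)phenoxy]phenyl hydrogen sulfate
Product: 15 3,5-dihydroxy-4-[3-hydroxy-5-(sulfooxy)phenoxy]phenyl hydrogen sulfate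
Conditions: H2 (1 atm), 10% Pd/C, MeOH–H2O, rt; then Dowex 50W (H+ form), 0 °C, freeze-drying
Reagents that add atoms: none
Why: Catalytic hydrogenolysis of three benzyl aryl ethers under neutral conditions. Aryl sulfate monoester salts are not reduced and, as salts, do not hydrolyse during the reaction.

## Compound list

1 | 5-bromo-2-fluorobenzaldehyde | O=Cc1cc(Br)ccc1F | starting material
2 | 4-bromo-2-(dimethoxymethyl)-1-fluorobenzene | COC(OC)c1cc(Br)ccc1F | intermediate
3 | [5-bromo-3-(dimethoxymethyl)-2-fluorophenyl]lithium | COC(OC)c1cc(Br)cc([Li])c1F | intermediate (not isolated)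
4 | 5-bromo-3-(dimethoxymethyl)-2-fluorobenzaldehyde | COC(OC)c1cc(Br)cc(C=O)c1F | intermediate (not isolated)
5 | 5-bromo-2-fluorobenzene-1,3-dicarbaldehyde | O=Cc1cc(Br)cc(C=O)c1F | intermediate
6 | 5-bromobenzene-1,3-diol | Oc1cc(O)cc(Br)c1 | starting material
7 | 3-(benzyloxy)-5-bromophenol | Oc1cc(Br)cc(OCc2ccccc2)c1 | intermediate
8 | 2-[3-(benzyloxy)-5-bromophenoxy]-5-bromobenzene-1,3-dicarbaldehyde | O=Cc1cc(Br)cc(C=O)c1Oc1cc(Br)cc(OCc2ccccc2)c1 | intermediate
9 | 2-[3-(benzyloxy)-5-bromophenoxy]-5-bromo-1,3-phenylene diformate | O=COc1cc(Br)cc(OC=O)c1Oc1cc(Br)cc(OCc2ccccc2)c1 | intermediate (not isolated)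
10 | 2-[3-(benzyloxy)-5-bromophenoxy]-5-bromobenzene-1,3-diol | Oc1cc(Br)cc(O)c1Oc1cc(Br)cc(OCc2ccccc2)c1 | intermediate
11 | 1,3-bis(benzyloxy)-2-[3-(benzyloxy)-5-bromophenoxy]-5-bromobenzene | Brc1cc(OCc2ccccc2)c(Oc2cc(Br)cc(OCc3ccccc3)c2)c(OCc2ccccc2)c1 | intermediate
12 | 2-{3-(benzyloxy)-5-[2,6-bis(benzyloxy)-4-(4,4,5,5-tetramethyl-1,3,2-dioxaborolan-2-yl)phenoxy]phenyl}-4,4,5,5-tetramethyl-1,3,2-dioxaborolane | CC1(C)OB(OC1(C)C)c1cc(OCc2ccccc2)c(Oc2cc(OCc3ccccc3)cc(B3OC(C)(C)C(C)(C)O3)c2)c(OCc2ccccc2)c1 | intermediate
13 | 3,5-bis(benzyloxy)-4-[3-(benzyloxy)-5-hydroxyphenoxy]phenol | Oc1cc(OCc2ccccc2)c(Oc2cc(O)cc(OCc3ccccc3)c2)c(OCc2ccccc2)c1 | intermediate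
14 | 3,5-bis(benzyloxy)-4-[3-(benzyloxy)-5-(sulfooxy)phenoxy]phenyl hydrogen sulfate | O=S(=O)(O)Oc1cc(OCc2ccccc2)cc(Oc2c(OCc3ccccc3)cc(OS(=O)(=O)O)cc2OCc2ccccc2)c1 | intermediate
15 | 3,5-dihydroxy-4-[3-hydroxy-5-(sulfooxy)phenoxy]phenyl hydrogen sulfate | O=S(=O)(O)Oc1cc(O)cc(Oc2c(O)cc(OS(=O)(=O)O)cc2O)c1 | target

## Step count and least certain steps

Total: 10 steps. Longest linear sequence: 9 steps (1 → 2 → 5 → 8 → 10 → 11 → 12 → 13 → 14 → 15). The conversion of 6 into 7 is a one-step branch.

Step 5 (key step). The likely failure is hydride migration competing with aryl migration in one or both peroxy adducts. The migrating carbon is meta to a formyl group and to bromine, and the donor is an aryloxy oxygen, which is weaker than an alkoxy oxygen; the outcome would be carboxylic acids in place of formates. The fallback sets out from 8 and returns at 10. Addition of MeMgBr (THF, −78 °C) to both formyl groups should give 1,1'-{2-[3-(benzyloxy)-5-bromophenoxy]-5-bromo-1,3-phenylene}di(ethan-1-ol) F1 as a mixture of racemic and meso diastereomers. Both stereocentres disappear when 2-iodoxybenzoic acid in DMSO oxidises it to 1,1'-{2-[3-(benzyloxy)-5-bromophenoxy]-5-bromo-1,3-phenylene}di(ethan-1-one) F2. Baeyer–Villiger oxidation of this diketone with CF3CO3H (from (CF3CO)2O and urea·H2O2, Na2HPO4, CH2Cl2) should give 2-[3-(benzyloxy)-5-bromophenoxy]-5-bromo-1,3-phenylene diacetate F3, because the only competitor of the aryl group in a methyl ketone is methyl, which migrates far more slowly. K2CO3 in methanol then cleaves the acetates to 10.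

Step 2. Deprotonation may occur at the position between the acetal and bromine, bromine may migrate between aryllithiums, or LiF may be lost to an aryne if the temperature rises; all stem from a bromoarene being metalated by a base. The fallback sets out from 1 and returns at 4, replacing deprotonation by halogen–metal exchange at a pre-set position. N-Iodosuccinimide in CF3SO3H should iodinate 1 at the carbon ortho to fluorine and meta to the formyl group, giving 5-bromo-2-fluoro-3-iodobenzaldehyde F4. Acetalisation as in step 1 gives 5-bromo-1-(dimethoxymethyl)-2-fluoro-3-iodobenzene F5. Exchange with iPrMgCl·LiCl at −40 °C, much faster at C–I than at C–Br, followed by DMF, gives acetal aldehyde 4, and the acid treatment of step 2 then gives 5.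

Step 7. Two C–Br bonds must both be borylated. Coupling of a formed boronate with unreacted bromide (oligomers) and reductive loss of bromine are the likely side processes, and the product of step 8 is sensitive to excess oxidant. The fallback sets out from 11 and returns at 13 with no new compound: palladium-catalysed C–O coupling with hydroxide (Pd2(dba)3, 2-di-tert-butylphosphino-2',4',6'-triisopropylbiphenyl, KOH, 1,4-dioxane–H2O, 100 °C) converts both bromides directly into phenols, so boron and peroxide are avoided.

Step 9. Sulfation of one of the two phenols may be incomplete, the activated rings may be C-sulfonated at higher temperature, and material may be lost in purifying a dianionic salt. The fallback sets out from 13 and returns at 14. 2,2,2-Trichloroethyl chlorosulfate with Et3N and 4-(dimethylamino)pyridine in THF should give the neutral diester 3,5-bis(benzyloxy)-4-{3-(benzyloxy)-5-[(2,2,2-trichloroethoxy)sulfonyloxy]phenoxy}phenyl 2,2,2-trichloroethyl sulfate F6, which can be chromatographed and checked for complete bis-sulfation. Zn and HCO2NH4 in methanol then remove both trichloroethyl groups by reductive elimination and give 14 as its ammonium salt.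

## Further compounds

F1 | step 5 | 1,1'-{2-[3-(benzyloxy)-5-bromophenoxy]-5-bromo-1,3-phenylene}di(ethan-1-ol) (mixture of racemic and meso diastereomers) | CC(O)c1cc(Br)cc(C(C)O)c1Oc1cc(Br)cc(OCc2ccccc2)c1
F2 | step 5 | 1,1'-{2-[3-(benzyloxy)-5-bromophenoxy]-5-bromo-1,3-phenylene}di(ethan-1-one) | CC(=O)c1cc(Br)cc(C(C)=O)c1Oc1cc(Br)cc(OCc2ccccc2)c1
F3 | step 5 | 2-[3-(benzyloxy)-5-bromophenoxy]-5-bromo-1,3-phenylene diacetate | CC(=O)Oc1cc(Br)cc(OC(C)=O)c1Oc1cc(Br)cc(OCc2ccccc2)c1
F4 | step 2 | 5-bromo-2-fluoro-3-iodobenzaldehyde | O=Cc1cc(Br)cc(I)c1F
F5 | step 2 | 5-bromo-1-(dimethoxymethyl)-2-fluoro-3-iodobenzene | COC(OC)c1cc(Br)cc(I)c1F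
F0 | step 7 | none | none
F6 | step 9 | 3,5-bis(benzyloxy)-4-{3-(benzyloxy)-5-[(2,2,2-trichloroethoxy)sulfonyloxy]phenoxy}phenyl 2,2,2-trichloroethyl sulfate | ClC(Cl)(Cl)COS(=O)(=O)Oc1cc(OCc2ccccc2)cc(Oc2c(OCc3ccccc3)cc(OS(=O)(=O)OCC(Cl)(Cl)Cl)cc2OCc2ccccc2)c1
A1 | alternative 1 | 2-[3-(pivaloyloxy)phenoxy]-1,3-phenylene bis(2,2-dimethylpropanoate) | CC(C)(C)C(=O)Oc1cccc(Oc2c(OC(=O)C(C)(C)C)cccc2OC(=O)C(C)(C)C)c1
A2 | alternative 1 | 5-hydroxy-2-[3-hydroxy-5-(pivaloyloxy)phenoxy]-1,3-phenylene bis(2,2-dimethylpropanoate) | CC(C)(C)C(=O)Oc1cc(O)cc(Oc2c(OC(=O)C(C)(C)C)cc(O)cc2OC(=O)C(C)(C)C)c1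
A3 | alternative 2 | rac-4-[3-(benzyloxy)-5-(methoxymethoxy)phenoxy]-3-(benzyloxy)cyclobut-2-en-1-one | O=C1C=C(OCc2ccccc2)C1Oc1cc(OCc2ccccc2)cc(OCOC)c1
A4 | alternative 2 | (triisopropylsilyloxy)ethyne | C#CO[Si](C(C)C)(C(C)C)C(C)C
A5 | alternative 2 | 2-[3-(benzyloxy)-5-(methoxymethoxy)phenoxy]-3-(benzyloxy)-5-(triisopropylsilyloxy)phenol | Oc1cc(O[Si](C(C)C)(C(C)C)C(C)C)cc(OCc2ccccc2)c1Oc1cc(OCc2ccccc2)cc(OCOC)c1
A6 | alternative 3 | dimethyl 2-[3-(benzyloxy)-5-(methoxymethoxy)phenoxy]malonate | COC(=O)C(Oc1cc(OCc2ccccc2)cc(OCOC)c1)C(=O)OC
A7 | alternative 3 | dimethyl 3-oxopentanedioate | COC(=O)CC(=O)CC(=O)OC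
A8 | alternative 3 | dimethyl 5-[3-(benzyloxy)-5-(methoxymethoxy)phenoxy]-2,4,6-trihydroxyisophthalate | COC(=O)c1c(O)c(Oc2cc(OCc3ccccc3)cc(OCOC)c2)c(O)c(C(=O)OC)c1O
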